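The route rests on disconnecting the bond between aromatic C6 of the chromanone's benzene ring and the benzylic stereocentre of the octanoic acid chain back to an allyl ether on O7. Because O7 lies between C6 (acid chain) and C8 (prenyl), this one oxygen of a symmetric phloroglucinol can hand both carbon groups to its neighbours. Heating the (S,E)-non-3-en-2-yl ether of 3,5-bis(methoxymethoxy)phenol causes an aromatic Claisen shift that makes the aryl–carbon bond, converts the carbinol centre into the (R)-benzylic centre and releases O7–H for a second O-to-C relay (prenyl) and final methylation. Aryllithium acylation and Mitsunobu closure then build the cis-dimethylpyranone ring.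

Key step: step 4

Remark: ring positions of intermediates are given in the chromanone numbering of the target (O1, C2, C3, C4, C4a, C5 to C8, C8a); MOM = methoxymethyl, TBS = tert-butyldimethylsilyl, TBDPS = tert-butyldiphenylsilyl.

Step 1
Reactants: 1 phloroglucinol
Product: 2 3,5-bis(methoxymethoxy)phenol
Conditions: MOMCl (2.0 equiv), i-Pr2NEt (2.2 equiv), CH2Cl2/DMF, 0 °C → rt; chromatography
Reagents that add atoms: chloromethyl methyl ether, COCCl
Why: Williamson-type O-alkylation; two equivalents should make the bis-ether the main component of a statistical mixture that is separated from mono- and tris-ethers, and the symmetry of phloroglucinol removes any regiochemical question.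

Step 2
Reactants: 3 (E)-non-3-en-2-one
Product: 4 (R,E)-non-3-en-2-ol
Conditions: (S)-1-methyl-3,3-diphenyltetrahydro-1H,3H-pyrrolo[1,2-c][1,3,2]oxazaborole ((S)-Me-CBS, 10 mol %), catecholborane, toluene, −78 °C; then MeOH, aq. NaOH
Reagents that add atoms: none
Why: Corey–Bakshi–Shibata reduction: the (S)-oxazaborolidine binds the carbonyl with the alkenyl group as the large substituent and directs hydride from catecholborane to one face, giving the (R)-allylic alcohol by 1,2-reduction at a temperature where hydroboration and conjugate reduction should not compete.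

Step 3
Reactants: 2 3,5-bis(methoxymethoxy)phenol; 4 (R,E)-non-3-en-2-ol
Product: 5 1,3-bis(methoxymethoxy)-5-{[(2S,3E)-non-3-en-2-yl]oxy}benzene
Conditions: PPh3, DIAD, toluene, 0 °C → rt
Reagents that add atoms: none
Why: Mitsunobu etherification: the phenol displaces the alkoxyphosphonium leaving group by SN2 with inversion, turning the (R)-carbinol into the (S)-aryl ether, and the non-polar solvent and low temperature disfavour ionisation and SN2′ attack.

Step 4
Reactants: 5 1,3-bis(methoxymethoxy)-5-{[(2S,3E)-non-3-en-2-yl]oxy}benzene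
Product: 7 2-[(2E,4R)-non-2-en-4-yl]-3,5-bis(methoxymethoxy)phenol, via ortho-dienone 6 (not isolated)
Conditions: N,N-diethylaniline (degassed), 150 °C, sealed tube
Reagents that add atoms: none
Why: On heating, the aryl allyl ether undergoes a concerted, suprafacial [3,3] sigmatropic shift through a chair transition state in which the O7–C(carbinol) bond breaks as the bond between an ortho ring carbon (the future C6) and the distal alkene carbon forms, giving ortho-dienone 6, which tautomerises to phenol 7. The closest known reaction type is the aromatic Claisen rearrangement of aryl ethers of enantioenriched (E)-secondary allylic alcohols with 1,3-chirality transfer. No ring is closed permanently; the only cyclic array is the six-membered pericyclic transition state. The new benzylic stereocentre is controlled by the (S)-carbinol centre together with the E alkene geometry: with the carbinol methyl pseudo-equatorial in the chair, the ring carbon is delivered to the alkene face from which oxygen departs, which gives the (R) centre and an E propenyl group. The step needs regiocontrol and faithful transfer of configuration: the two ortho positions of the 3,5-bis(methoxymethoxy)phenyl ring are equivalent by symmetry, so only one constitution can form, and the electron-rich ring should let the shift run at moderate temperature in a basic, non-ionising medium, which disfavours ionisation to an allyl cation and the later abnormal Claisen isomerisation of the product.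

Step 5
Reactants: 7 2-[(2E,4R)-non-2-en-4-yl]-3,5-bis(methoxymethoxy)phenol
Product: 8 2-[(3R)-oct-1-en-3-yl]-3,5-bis(methoxymethoxy)phenol
Conditions: ethylene (1–5 bar), [RuCl2(=CH-C6H4-2-O-i-Pr)(H2IMes)] (second-generation Hoveyda–Grubbs catalyst, H2IMes = 1,3-dimesitylimidazolidin-2-ylidene, 5 mol %), 1,4-benzoquinone (10 mol %), CH2Cl2, 40 °C
Reagents that add atoms: ethylene, C=C
Why: Ethenolysis (cross-metathesis with ethylene): excess ethylene drives exchange of the ethylidene terminus for methylene with loss of propene, and benzoquinone is added to quench ruthenium hydrides that could move the double bond toward the benzylic stereocentre.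

Step 6
Reactants: 8 2-[(3R)-oct-1-en-3-yl]-3,5-bis(methoxymethoxy)phenol; 9 2-methylbut-3-yn-2-ol
Product: 11 1,5-bis(methoxymethoxy)-3-[(2-methylbut-3-yn-2-yl)oxy]-2-[(3R)-oct-1-en-3-yl]benzene, via propargylic trifluoroacetate 10 (not isolated)
Conditions: 9, (CF3CO)2O, DBU, MeCN, −5 °C; then added to 8, DBU, CuCl2·2H2O (1 mol %), MeCN, −5 → 0 °C
Reagents that add atoms: none
Why: Copper-catalysed propargylic etherification (Godfrey-type): the tertiary propargylic trifluoroacetate made in the flask forms a copper acetylide/allenylidene species that the phenoxide captures at the tertiary carbon, a method that tolerates ortho-substituted phenols.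

Step 7
Reactants: 11 1,5-bis(methoxymethoxy)-3-[(2-methylbut-3-yn-2-yl)oxy]-2-[(3R)-oct-1-en-3-yl]benzene
Product: 14 3,5-bis(methoxymethoxy)-2-(3-methylbut-2-en-1-yl)-6-[(3R)-oct-1-en-3-yl]phenol, via 1,1-dimethylallyl ether 12 (not isolated), via prenyl dienone 13 (not isolated)
Conditions: H2 (1 atm), Pd/CaCO3 poisoned with Pb(OAc)2 (Lindlar catalyst), quinoline, toluene, rt, stopped at one equivalent of H2; filtered through Celite; filtrate heated at 110 °C
Reagents that add atoms: none
Why: Lindlar semi-hydrogenation reduces the terminal alkyne much faster than the monosubstituted alkene, and the resulting 1,1-dimethylallyl aryl ether undergoes an aromatic Claisen rearrangement to the only free ortho position (the future C8), which after tautomerisation of dienone 13 places a linear prenyl group next to the freed O7–H.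

Step 8
Reactants: 14 3,5-bis(methoxymethoxy)-2-(3-methylbut-2-en-1-yl)-6-[(3R)-oct-1-en-3-yl]phenol
Product: 15 3-methoxy-1,5-bis(methoxymethoxy)-2-(3-methylbut-2-en-1-yl)-4-[(3R)-oct-1-en-3-yl]benzene
Conditions: MeI, K2CO3, DMF, rt → 40 °C
Reagents that add atoms: iodomethane, CI
Why: Williamson O-methylation of the hindered phenol, the only acidic site, with a small electrophile.

Step 9
Reactants: 15 3-methoxy-1,5-bis(methoxymethoxy)-2-(3-methylbut-2-en-1-yl)-4-[(3R)-oct-1-en-3-yl]benzene
Product: 17 (3R)-3-[2-methoxy-4,6-bis(methoxymethoxy)-3-(3-methylbut-2-en-1-yl)phenyl]octan-1-ol, via B-alkyl-9-BBN borane 16 (not isolated)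
Conditions: 9-borabicyclo[3.3.1]nonane (9-BBN, 1.5 equiv), THF, 0 °C → rt; then aq. NaOH, H2O2, 0 °C
Reagents that add atoms: hydrogen peroxide, OO
Why: Brown hydroboration–oxidation: the bulky 9-BBN adds anti-Markovnikov to the monosubstituted vinyl group much faster than to the trisubstituted prenyl alkene, and oxidation of the C–B bond gives the primary alcohol without affecting the adjacent stereocentre.

Step 10
Reactants: 17 (3R)-3-[2-methoxy-4,6-bis(methoxymethoxy)-3-(3-methylbut-2-en-1-yl)phenyl]octan-1-ol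
Product: 18 tert-butyl({(3R)-3-[2-methoxy-4,6-bis(methoxymethoxy)-3-(3-methylbut-2-en-1-yl)phenyl]octyl}oxy)dimethylsilane
Conditions: TBSCl, imidazole, DMF, rt
Reagents that add atoms: tert-butyldimethylsilyl chloride, CC(C)(C)[Si](C)(C)Cl
Why: Standard silylation of the primary alcohol, masking it against n-BuLi in step 14.

Step 11
Reactants: 19 ethyl (R)-3-hydroxybutanoate
Product: 21 ethyl (2R,3R)-3-hydroxy-2-methylbutanoate, via dilithium alkoxide enolate 20 (not isolated)
Conditions: LDA (commercial solution, 2.2 equiv), THF, −50 → −20 °C; MeI, DMPU, −78 → 0 °C; aq. NH4Cl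
Reagents that add atoms: iodomethane, CI
Why: Fráter–Seebach alkylation: the chelated dilithium alkoxide–enolate is methylated on the face opposite the C3 methyl group, which sets C2 anti to the existing (R)-carbinol centre and gives the (2R,3R) ester.

Step 12
Reactants: 21 ethyl (2R,3R)-3-hydroxy-2-methylbutanoate
Product: 22 (2R,3R)-3-hydroxy-N-methoxy-N,2-dimethylbutanamide
Conditions: MeNHOMe·HCl, i-PrMgCl, THF, −20 → 0 °C
Reagents that add atoms: N,O-dimethylhydroxylamine hydrochloride, CNOC.Cl
Why: Weinreb amidation of the ester with the magnesium amide formed in the flask; the hydroxyl is carried as its magnesium alkoxide, which should prevent β-elimination and epimerisation at C2.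

Step 13
Reactants: 22 (2R,3R)-3-hydroxy-N-methoxy-N,2-dimethylbutanamide
Product: 23 (2R,3R)-3-[(tert-butyldiphenylsilyl)oxy]-N-methoxy-N,2-dimethylbutanamide
Conditions: TBDPSCl, imidazole, DMF, rt
Reagents that add atoms: tert-butyldiphenylsilyl chloride, CC(C)(C)[Si](Cl)(c1ccccc1)c1ccccc1
Why: Imidazole-mediated silylation of the secondary alcohol; the bulky TBDPS ether is chosen to survive n-BuLi, buffered HF and the Lewis acid used later while the primary TBS ether is removed.

Step 14
Reactants: 18 tert-butyl({(3R)-3-[2-methoxy-4,6-bis(methoxymethoxy)-3-(3-methylbut-2-en-1-yl)phenyl]octyl}oxy)dimethylsilane; 23 (2R,3R)-3-[(tert-butyldiphenylsilyl)oxy]-N-methoxy-N,2-dimethylbutanamide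
Product: 25 (2R,3R)-1-{3-[(3R)-1-(tert-butyldimethylsilyloxy)octan-3-yl]-4-methoxy-2,6-bis(methoxymethoxy)-5-(3-methylbut-2-en-1-yl)phenyl}-3-(tert-butyldiphenylsilyloxy)-2-methylbutan-1-one, via aryllithium 24 (not isolated)
Conditions: n-BuLi (1.2 equiv), THF, 0 °C, 1 h; then 23, −78 → 0 °C; aq. NH4Cl
Reagents that add atoms: none
Why: Directed ortho-metalation: the only remaining aryl C–H (C4a) lies between two methoxymethoxy groups that both coordinate lithium, and the aryllithium is acylated by the Weinreb amide, whose N-methoxy group holds the addition product until work-up so that no over-addition occurs and the side-chain stereocentres stay untouched if the addition is run cold.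

Step 15
Reactants: 25 (2R,3R)-1-{3-[(3R)-1-(tert-butyldimethylsilyloxy)octan-3-yl]-4-methoxy-2,6-bis(methoxymethoxy)-5-(3-methylbut-2-en-1-yl)phenyl}-3-(tert-butyldiphenylsilyloxy)-2-methylbutan-1-one
Product: 26 (2R,3R)-3-(tert-butyldiphenylsilyloxy)-1-{3-[(3R)-1-hydroxyoctan-3-yl]-4-methoxy-2,6-bis(methoxymethoxy)-5-(3-methylbut-2-en-1-yl)phenyl}-2-methylbutan-1-one
Conditions: HF·pyridine, pyridine, THF, 0 °C
Reagents that add atoms: none
Why: Selective protodesilylation: buffered HF·pyridine cleaves the unhindered primary TBS ether far faster than the secondary TBDPS ether and leaves the aryl MOM acetals and the prenyl group alone.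

Step 16
Reactants: 26 (2R,3R)-3-(tert-butyldiphenylsilyloxy)-1-{3-[(3R)-1-hydroxyoctan-3-yl]-4-methoxy-2,6-bis(methoxymethoxy)-5-(3-methylbut-2-en-1-yl)phenyl}-2-methylbutan-1-one
Product: 28 (3R)-3-{3-[(2R,3R)-3-(tert-butyldiphenylsilyloxy)-2-methylbutanoyl]-6-methoxy-2,4-bis(methoxymethoxy)-5-(3-methylbut-2-en-1-yl)phenyl}octanoic acid, via aldehyde 27 (not isolated)
Conditions: 2,2,6,6-tetramethylpiperidin-1-oxyl (TEMPO, 20 mol %), PhI(OAc)2 (2.5 equiv), MeCN/H2O (pH 7 buffer), rt
Reagents that add atoms: water, O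
Why: TEMPO/PhI(OAc)2 oxidation in aqueous acetonitrile takes the primary alcohol through aldehyde 27 and its hydrate to the acid without touching the trisubstituted alkene, the fully substituted aryl ethers or the silyl ether, and the non-basic medium spares the α-stereocentre of the ketone.

Step 17
Reactants: 28 (3R)-3-{3-[(2R,3R)-3-(tert-butyldiphenylsilyloxy)-2-methylbutanoyl]-6-methoxy-2,4-bis(methoxymethoxy)-5-(3-methylbut-2-en-1-yl)phenyl}octanoic acid
Product: 29 (3R)-3-{3-[(2R,3R)-3-(tert-butyldiphenylsilyloxy)-2-methylbutanoyl]-2,4-dihydroxy-6-methoxy-5-(3-methylbut-2-en-1-yl)phenyl}octanoic acid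
Conditions: ZnBr2, n-PrSH, CH2Cl2, 0 °C, short reaction time
Reagents that add atoms: none
Why: Lewis acid-assisted thiolytic cleavage of the two aryl MOM acetals, both activated by the neighbouring ketone; the brief, cold, aprotic conditions should leave the TBDPS ether intact and avoid acid-catalysed cyclisation of the prenyl group onto O1–H.

Step 18
Reactants: 29 (3R)-3-{3-[(2R,3R)-3-(tert-butyldiphenylsilyloxy)-2-methylbutanoyl]-2,4-dihydroxy-6-methoxy-5-(3-methylbut-2-en-1-yl)phenyl}octanoic acid
Product: 30 (4R)-8-[(2R,3R)-3-(tert-butyldiphenylsilyloxy)-2-methylbutanoyl]-7-hydroxy-5-methoxy-6-(3-methylbut-2-en-1-yl)-4-pentylchroman-2-one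
Conditions: EDC·HCl, 4-(dimethylamino)pyridine (cat.), CH2Cl2 (dilute), 0 °C → rt
Reagents that add atoms: none
Why: Carbodiimide-mediated (Steglich-type) lactonisation: only O5–H can reach the activated carboxyl, through a six-membered ring, while O1–H stays hydrogen-bonded to the ketone, so the two phenols are told apart.

Step 19
Reactants: 30 (4R)-8-[(2R,3R)-3-(tert-butyldiphenylsilyloxy)-2-methylbutanoyl]-7-hydroxy-5-methoxy-6-(3-methylbut-2-en-1-yl)-4-pentylchroman-2-one
Product: 31 (4R)-7-hydroxy-8-[(2R,3R)-3-hydroxy-2-methylbutanoyl]-5-methoxy-6-(3-methylbut-2-en-1-yl)-4-pentylchroman-2-one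
Conditions: HF·pyridine, THF, rt → 40 °C
Reagents that add atoms: none
Why: Fluoride-induced cleavage of the TBDPS ether under mildly acidic conditions, chosen because basic fluoride could trigger retro-aldol cleavage or elimination of the β-hydroxy ketone or open the aryl lactone.

Step 20
Reactants: 31 (4R)-7-hydroxy-8-[(2R,3R)-3-hydroxy-2-methylbutanoyl]-5-methoxy-6-(3-methylbut-2-en-1-yl)-4-pentylchroman-2-one
Product: 32 tricyclic lactone–chromanone: (2S,3R)-7-methoxy-2,3-dimethyl-8-(3-methylbut-2-en-1-yl)chroman-4-one whose O5 and C6 are bridged by –CO–CH2–CH(pentyl)– as a six-membered aryl lactone, (R) at the pentyl-bearing carbon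
Conditions: PPh3, DIAD, THF, 0 °C → rt
Reagents that add atoms: none
Why: Intramolecular Mitsunobu etherification: the acidic, ketone-chelated O1–H attacks the activated carbinol in a 6-exo-tet SN2 closure with inversion, converting the (3R)-carbinol into C2 of (S) configuration, cis to the untouched (R)-C3 methyl group.

Step 21
Reactants: 32 tricyclic lactone–chromanone
Product: 33 (3R)-3-[(2S,3R)-5-hydroxy-7-methoxy-2,3-dimethyl-8-(3-methylbut-2-en-1-yl)-4-oxochroman-6-yl]octanoic acid (CNP0217102.1)
Conditions: LiOH·H2O (2.5 equiv), THF/H2O, 0 °C, short reaction time; then 1 M HCl to pH 3–4, 0 °C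
Reagents that add atoms: lithium hydroxide, [Li+].[OH-]
Why: Saponification of the aryl lactone, by far the most electrophilic carbonyl present; the C5 phenoxide set free is conjugated with the C4 ketone and should suppress enolisation toward C3, and cold, brief exposure followed by mild acidification is meant to preserve the cis-2,3-dimethyl arrangement.

Compound list
1 | phloroglucinol (benzene-1,3,5-triol) | Oc1cc(O)cc(O)c1 | starting material
2 | 3,5-bis(methoxymethoxy)phenol | COCOc1cc(O)cc(OCOC)c1 | intermediate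
3 | (E)-non-3-en-2-one | CC(=O)/C=C/CCCCC | starting material
4 | (R,E)-non-3-en-2-ol | C[C@@H](O)/C=C/CCCCC | intermediate
5 | 1,3-bis(methoxymethoxy)-5-{[(2S,3E)-non-3-en-2-yl]oxy}benzene | C[C@H](Oc1cc(OCOC)cc(OCOC)c1)/C=C/CCCCC | intermediate
6 | (6R)-6-[(2E,4R)-non-2-en-4-yl]-3,5-bis(methoxymethoxy)cyclohexa-2,4-dien-1-one (ortho-dienone) | CCCCC[C@H](/C=C/C)[C@H]1C(=O)C=C(OCOC)C=C1OCOC | intermediate
7 | 2-[(2E,4R)-non-2-en-4-yl]-3,5-bis(methoxymethoxy)phenol | CCCCC[C@H](/C=C/C)c1c(O)cc(OCOC)cc1OCOC | intermediate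
8 | 2-[(3R)-oct-1-en-3-yl]-3,5-bis(methoxymethoxy)phenol | CCCCC[C@H](C=C)c1c(O)cc(OCOC)cc1OCOC | intermediate
9 | 2-methylbut-3-yn-2-ol | CC(C)(O)C#C | starting material
10 | 2-methylbut-3-yn-2-yl trifluoroacetate | CC(C)(OC(=O)C(F)(F)F)C#C | intermediate
11 | 1,5-bis(methoxymethoxy)-3-[(2-methylbut-3-yn-2-yl)oxy]-2-[(3R)-oct-1-en-3-yl]benzene | CCCCC[C@H](C=C)c1c(OC(C)(C)C#C)cc(OCOC)cc1OCOC | intermediate
12 | 1,5-bis(methoxymethoxy)-3-[(2-methylbut-3-en-2-yl)oxy]-2-[(3R)-oct-1-en-3-yl]benzene | CCCCC[C@H](C=C)c1c(OC(C)(C)C=C)cc(OCOC)cc1OCOC | intermediate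
13 | 3,5-bis(methoxymethoxy)-6-(3-methylbut-2-en-1-yl)-2-[(3R)-oct-1-en-3-yl]cyclohexa-2,4-dien-1-one (both epimers at ring C6) | CCCCC[C@H](C=C)C1=C(OCOC)C=C(OCOC)C(CC=C(C)C)C1=O | intermediate
14 | 3,5-bis(methoxymethoxy)-2-(3-methylbut-2-en-1-yl)-6-[(3R)-oct-1-en-3-yl]phenol | CCCCC[C@H](C=C)c1c(O)c(CC=C(C)C)c(OCOC)cc1OCOC | intermediate
15 | 3-methoxy-1,5-bis(methoxymethoxy)-2-(3-methylbut-2-en-1-yl)-4-[(3R)-oct-1-en-3-yl]benzene | CCCCC[C@H](C=C)c1c(OC)c(CC=C(C)C)c(OCOC)cc1OCOC | intermediate
16 | B-alkyl-9-borabicyclo[3.3.1]nonane adduct of 15, boron on the terminal carbon of the former vinyl group (benzylic centre spatially unchanged) | CCCCC[C@H](CCB1C2CCCC1CCC2)c1c(OC)c(CC=C(C)C)c(OCOC)cc1OCOC | intermediate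
17 | (3R)-3-[2-methoxy-4,6-bis(methoxymethoxy)-3-(3-methylbut-2-en-1-yl)phenyl]octan-1-ol | CCCCC[C@H](CCO)c1c(OC)c(CC=C(C)C)c(OCOC)cc1OCOC | intermediate
18 | tert-butyl({(3R)-3-[2-methoxy-4,6-bis(methoxymethoxy)-3-(3-methylbut-2-en-1-yl)phenyl]octyl}oxy)dimethylsilane | CCCCC[C@H](CCO[Si](C)(C)C(C)(C)C)c1c(OC)c(CC=C(C)C)c(OCOC)cc1OCOC | intermediate
19 | ethyl (R)-3-hydroxybutanoate | C[C@@H](O)CC(=O)OCC | starting material
20 | dilithium alkoxide–enolate of 19 (enolate oxygen cis to C3, chelated) | [Li+].[Li+].CCO/C([O-])=C/[C@@H](C)[O-] | intermediate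
21 | ethyl (2R,3R)-3-hydroxy-2-methylbutanoate | C[C@@H](O)[C@@H](C)C(=O)OCC | intermediate
22 | (2R,3R)-3-hydroxy-N-methoxy-N,2-dimethylbutanamide | C[C@@H](O)[C@@H](C)C(=O)N(C)OC | intermediate
23 | (2R,3R)-3-[(tert-butyldiphenylsilyl)oxy]-N-methoxy-N,2-dimethylbutanamide | C[C@@H](O[Si](c1ccccc1)(c1ccccc1)C(C)(C)C)[C@@H](C)C(=O)N(C)OC | intermediate
24 | {3-[(3R)-1-(tert-butyldimethylsilyloxy)octan-3-yl]-4-methoxy-2,6-bis(methoxymethoxy)-5-(3-methylbut-2-en-1-yl)phenyl}lithium | CCCCC[C@H](CCO[Si](C)(C)C(C)(C)C)c1c(OC)c(CC=C(C)C)c(OCOC)c([Li])c1OCOC | intermediate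
25 | (2R,3R)-1-{3-[(3R)-1-(tert-butyldimethylsilyloxy)octan-3-yl]-4-methoxy-2,6-bis(methoxymethoxy)-5-(3-methylbut-2-en-1-yl)phenyl}-3-(tert-butyldiphenylsilyloxy)-2-methylbutan-1-one | CCCCC[C@H](CCO[Si](C)(C)C(C)(C)C)c1c(OC)c(CC=C(C)C)c(OCOC)c(C(=O)[C@H](C)[C@@H](C)O[Si](c2ccccc2)(c2ccccc2)C(C)(C)C)c1OCOC | intermediate
26 | (2R,3R)-3-(tert-butyldiphenylsilyloxy)-1-{3-[(3R)-1-hydroxyoctan-3-yl]-4-methoxy-2,6-bis(methoxymethoxy)-5-(3-methylbut-2-en-1-yl)phenyl}-2-methylbutan-1-one | CCCCC[C@H](CCO)c1c(OC)c(CC=C(C)C)c(OCOC)c(C(=O)[C@H](C)[C@@H](C)O[Si](c2ccccc2)(c2ccccc2)C(C)(C)C)c1OCOC | intermediate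
27 | (3R)-3-{3-[(2R,3R)-3-(tert-butyldiphenylsilyloxy)-2-methylbutanoyl]-6-methoxy-2,4-bis(methoxymethoxy)-5-(3-methylbut-2-en-1-yl)phenyl}octanal | CCCCC[C@H](CC=O)c1c(OC)c(CC=C(C)C)c(OCOC)c(C(=O)[C@H](C)[C@@H](C)O[Si](c2ccccc2)(c2ccccc2)C(C)(C)C)c1OCOC | intermediate
28 | (3R)-3-{3-[(2R,3R)-3-(tert-butyldiphenylsilyloxy)-2-methylbutanoyl]-6-methoxy-2,4-bis(methoxymethoxy)-5-(3-methylbut-2-en-1-yl)phenyl}octanoic acid | CCCCC[C@H](CC(=O)O)c1c(OC)c(CC=C(C)C)c(OCOC)c(C(=O)[C@H](C)[C@@H](C)O[Si](c2ccccc2)(c2ccccc2)C(C)(C)C)c1OCOC | intermediate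
29 | (3R)-3-{3-[(2R,3R)-3-(tert-butyldiphenylsilyloxy)-2-methylbutanoyl]-2,4-dihydroxy-6-methoxy-5-(3-methylbut-2-en-1-yl)phenyl}octanoic acid | CCCCC[C@H](CC(=O)O)c1c(OC)c(CC=C(C)C)c(O)c(C(=O)[C@H](C)[C@@H](C)O[Si](c2ccccc2)(c2ccccc2)C(C)(C)C)c1O | intermediate
30 | (4R)-8-[(2R,3R)-3-(tert-butyldiphenylsilyloxy)-2-methylbutanoyl]-7-hydroxy-5-methoxy-6-(3-methylbut-2-en-1-yl)-4-pentylchroman-2-one | CCCCC[C@@H]1CC(=O)Oc2c1c(OC)c(CC=C(C)C)c(O)c2C(=O)[C@H](C)[C@@H](C)O[Si](c3ccccc3)(c3ccccc3)C(C)(C)C | intermediate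
31 | (4R)-7-hydroxy-8-[(2R,3R)-3-hydroxy-2-methylbutanoyl]-5-methoxy-6-(3-methylbut-2-en-1-yl)-4-pentylchroman-2-one | CCCCC[C@@H]1CC(=O)Oc2c1c(OC)c(CC=C(C)C)c(O)c2C(=O)[C@H](C)[C@@H](C)O | intermediate
32 | tricyclic lactone–chromanone: (2S,3R)-7-methoxy-2,3-dimethyl-8-(3-methylbut-2-en-1-yl)chroman-4-one whose O5 and C6 are bridged by –CO–CH2–CH(pentyl)– as a six-membered aryl lactone, (R) at the pentyl-bearing carbon | CCCCC[C@@H]1CC(=O)Oc2c1c(OC)c(CC=C(C)C)c1O[C@@H](C)[C@@H](C)C(=O)c21 | intermediate
33 | (3R)-3-[(2S,3R)-5-hydroxy-7-methoxy-2,3-dimethyl-8-(3-methylbut-2-en-1-yl)-4-oxochroman-6-yl]octanoic acid (CNP0217102.1) | CCCCC[C@H](CC(=O)O)c1c(O)c2c(c(CC=C(C)C)c1OC)O[C@@H](C)[C@@H](C)C2=O | target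

Total step count: 21 steps.
Longest linear sequence: 17 steps (from 1 through steps 1, 3 to 10 and 14 to 21; the branch from 3 is equally long, the branch from 19 is 11 steps).

Steps most likely to fail

Step 14. The doubly ortho-substituted aryllithium may act as a base toward the α-branched amide (α-deprotonation followed by loss of silanolate, or simply no addition), and metalation could compete at the benzylic/allylic CH2 of the prenyl group. The fallback sets out from 18 and 23 and comes back at 25. Amide 23 would be reduced with i-Bu2AlH in THF at −78 °C to (2R,3R)-3-(tert-butyldiphenylsilyloxy)-2-methylbutanal F1. Aryllithium 24, generated from 18 as in step 14, would be added to F1 at −78 °C, where the far more electrophilic aldehyde should outrun proton transfer, to give the benzylic carbinol F2 as both epimers at the new carbinol carbon. Oxidation with Dess–Martin periodinane (NaHCO3, CH2Cl2) would converge both epimers on ketone 25.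

Step 5. Turnover may be slow at the alkene next to the branched benzylic carbon, and ruthenium hydride species may move the double bond into conjugation with the arene, which would erase the benzylic stereocentre. The fallback sets out from 7 and comes back at 8. The propenyl group would be dihydroxylated (K2OsO4·2H2O cat., N-methylmorpholine N-oxide, acetone/H2O) to the diol F3. Glycol cleavage with NaIO4 (THF/pH 7 buffer, 0 °C) would give the aldehyde, held by the ortho phenol as its ring tautomer, (3S)-4,6-bis(methoxymethoxy)-3-pentyl-2,3-dihydro-1-benzofuran-2-ol F4 (benzylic centre spatially unchanged). Wittig methylenation with Ph3P=CH2 (from Ph3PCH3Br and KN(SiMe3)2, THF, −78 → 0 °C) would open the lactol and return to vinyl phenol 8.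

Step 21. Hydroxide may enolise the ketone or open the pyranone ring by retro-oxa-Michael reaction, epimerising the cis-2,3-dimethyl unit toward the trans isomer, and the hydroxy acid may re-lactonise on acidification. The fallback sets out from 32 and comes back at 33. The aryl lactone would be opened by acid-catalysed alcoholysis in allyl alcohol (pyridinium p-toluenesulfonate cat., 50 °C) to allyl (3R)-3-[(2S,3R)-5-hydroxy-7-methoxy-2,3-dimethyl-8-(3-methylbut-2-en-1-yl)-4-oxochroman-6-yl]octanoate F5, in which the freed C5–OH is chelated to the C4 ketone. Deallylation with Pd(PPh3)4 (cat.) and PhSiH3 in CH2Cl2 at rt would then release acid 33 without base.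

Further compounds
F1 | step 14 | (2R,3R)-3-(tert-butyldiphenylsilyloxy)-2-methylbutanal | C[C@@H](O[Si](c1ccccc1)(c1ccccc1)C(C)(C)C)[C@@H](C)C=O
F2 | step 14 | benzylic carbinol from addition of 24 to F1 (both epimers at the new carbinol carbon, side-chain stereocentres as in F1) | CCCCC[C@H](CCO[Si](C)(C)C(C)(C)C)c1c(OC)c(CC=C(C)C)c(OCOC)c(C(O)[C@H](C)[C@@H](C)O[Si](c2ccccc2)(c2ccccc2)C(C)(C)C)c1OCOC
F3 | step 5 | 2-(2,3-dihydroxynonan-4-yl)-3,5-bis(methoxymethoxy)phenol (diol epimers at the two new carbinol carbons, benzylic centre spatially unchanged) | CCCCC[C@H](C(O)C(C)O)c1c(O)cc(OCOC)cc1OCOC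
F4 | step 5 | (3S)-4,6-bis(methoxymethoxy)-3-pentyl-2,3-dihydro-1-benzofuran-2-ol (both anomers) | CCCCC[C@@H]1C(O)Oc2cc(OCOC)cc(OCOC)c21
F5 | step 21 | allyl (3R)-3-[(2S,3R)-5-hydroxy-7-methoxy-2,3-dimethyl-8-(3-methylbut-2-en-1-yl)-4-oxochroman-6-yl]octanoate | CCCCC[C@H](CC(=O)OCC=C)c1c(O)c2c(c(CC=C(C)C)c1OC)O[C@@H](C)[C@@H](C)C2=O
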